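## Retrosynthetic overview

1. Target ⇒ protected bicycle; ring B (pyran) is closed last through the O2–C3 bond by cycloisomerization of a 4-oxo-2-alkynylcyclohexenecarbaldehyde, after C1 is placed on C8a by a vinylogous Mukaiyama reaction.
2. C4–C4a ⇒ Sonogashira coupling of a ring A vinylogous triflate with a side-chain alkyne.
3. Ring A (formed first) ⇒ intramolecular Claisen condensation (C5–C6) of a methyl ketone ester; its key C8–C8a bond ⇒ photochemical Wolff rearrangement (retention) of a diazoketone.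
4. Both methyl-bearing diol units (C7/C8 and C1'/C2') ⇒ one monoacid made from D-tartrate acetonide by enolate methylation; C3'=C4' ⇒ Z-enol triflate/methyl cross-coupling; C5' ⇒ (S)-1-bromo-2-methylbutane.
5. Ring order: carbocycle (ring A) by Claisen condensation, then pyran (ring B) by cycloisomerization.

Numbering: isochromene numbering C1–C8a for the bicycle (ring A = carbocycle, ring B = pyran); C1' (tertiary carbinol) to C7' for the side chain, C5' being the methyl-bearing CH.

Assumption: the lithium enolate of the tartrate acetonide is methylated with retention (methyl cis to the neighbouring ester), as established for this enolate; the route has not been run and the selectivities given are expectations.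

## Route

Step 1
Reactants: 1 dimethyl (4S,5S)-2,2-dimethyl-1,3-dioxolane-4,5-dicarboxylate
Product: 3 dimethyl (4S,5S)-2,2,4-trimethyl-1,3-dioxolane-4,5-dicarboxylate, via lithium enolate 2 (not isolated)
Conditions: LiN(iPr)2 (1.05 equiv), THF/DMPU, −78 °C; then MeI, −78 to −20 °C
Reagents that add atoms: methyl iodide, CI
Why: Seebach-type enolate alkylation of the tartrate acetonide, in which the electrophile enters cis to the neighbouring ester (retention), so the quaternary centre (later C7 and C1') is set by the adjacent tartrate centre.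

Step 2
Reactants: 3 dimethyl (4S,5S)-2,2,4-trimethyl-1,3-dioxolane-4,5-dicarboxylate
Product: 4 (4S,5S)-5-(methoxycarbonyl)-2,2,5-trimethyl-1,3-dioxolane-4-carboxylic acid
Conditions: KOH (1.0 equiv), MeOH/H2O, 0 °C to rt; then aq. HCl to pH 2
Reagents that add atoms: potassium hydroxide, [K+].[OH-]
Why: Saponification with one equivalent of hydroxide cleaves the ester on the tertiary carbon much faster than the one on the quaternary carbon, and neither stereocentre is touched.

Step 3
Reactants: 4 (4S,5S)-5-(methoxycarbonyl)-2,2,5-trimethyl-1,3-dioxolane-4-carboxylic acid; 5 (S)-1-bromo-2-methylbutane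
Product: 8 methyl (4S,5S)-2,2,4-trimethyl-5-[(3S)-3-methylpentanoyl]-1,3-dioxolane-4-carboxylate, via acid chloride 6 (not isolated), via Grignard reagent 7 (not isolated)
Conditions: 4: (COCl)2, DMF (cat.), CH2Cl2, 0 °C to rt, evaporate; 5: Mg, THF, rt; then 6 + 7, Fe(acac)3 (3 mol %), THF, −78 °C
Reagents that add atoms: none
Why: Iron-catalysed acylation of a Grignard reagent by an acid chloride is faster than addition to the new ketone or the hindered ester, and the (S)-methyl centre is beta to magnesium and cannot racemise.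

Step 4
Reactants: 8 methyl (4S,5S)-2,2,4-trimethyl-5-[(3S)-3-methylpentanoyl]-1,3-dioxolane-4-carboxylate
Product: 10 methyl (4S,5S)-2,2,4-trimethyl-5-[(1Z,3S)-3-methyl-1-(trifluoromethylsulfonyloxy)pent-1-en-1-yl]-1,3-dioxolane-4-carboxylate, via lithium enolate 9 (not isolated)
Conditions: LiN(SiMe3)2 (1.1 equiv), THF, −78 °C; then PhNTf2, −78 to 0 °C
Reagents that add atoms: N-phenylbis(trifluoromethanesulfonimide), O=S(=O)(N(c1ccccc1)S(=O)(=O)C(F)(F)F)C(F)(F)F
Why: Kinetic deprotonation at the less hindered CH2 gives the Z enolate (allylic strain keeps the sec-butyl group cis to oxygen and away from the dioxolane), which is trapped by enolate O-sulfonylation.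

Step 5
Reactants: 10 methyl (4S,5S)-2,2,4-trimethyl-5-[(1Z,3S)-3-methyl-1-(trifluoromethylsulfonyloxy)pent-1-en-1-yl]-1,3-dioxolane-4-carboxylate
Product: 11 methyl (4S,5R)-2,2,4-trimethyl-5-[(2E,4S)-4-methylhex-2-en-2-yl]-1,3-dioxolane-4-carboxylate
Conditions: MeMgBr (1.5 equiv), Fe(acac)3 (5 mol %), THF/NMP, −30 °C
Reagents that add atoms: methylmagnesium bromide, C[Mg]Br
Why: Iron-catalysed cross-coupling of an alkenyl triflate with a Grignard reagent (Kochi-type) goes with retention of alkene geometry, so the Z triflate gives the E trisubstituted alkene before the hindered ester is attacked.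

Step 6
Reactants: 11 methyl (4S,5R)-2,2,4-trimethyl-5-[(2E,4S)-4-methylhex-2-en-2-yl]-1,3-dioxolane-4-carboxylate
Product: 13 (4R,5R)-4-ethynyl-2,2,4-trimethyl-5-[(2E,4S)-4-methylhex-2-en-2-yl]-1,3-dioxolane, via aldehyde 12 (not isolated)
Conditions: iBu2AlH (1.1 equiv), CH2Cl2, −78 °C; then MeOH, K2CO3, dimethyl (1-diazo-2-oxopropyl)phosphonate, −78 °C to rt
Reagents that add atoms: dimethyl (1-diazo-2-oxopropyl)phosphonate, CC(=O)C(=[N+]=[N-])P(=O)(OC)OC
Why: Partial reduction of the alpha-alkoxy ester stops at the chelated hemiacetal, and the released aldehyde is homologated in the same flask by Ohira–Bestmann alkynylation; the quaternary alpha carbon cannot epimerise.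

Step 7
Reactants: 4 (4S,5S)-5-(methoxycarbonyl)-2,2,5-trimethyl-1,3-dioxolane-4-carboxylic acid
Product: 15 methyl (4S,5S)-5-(diazoacetyl)-2,2,4-trimethyl-1,3-dioxolane-4-carboxylate, via mixed anhydride 14 (not isolated)
Conditions: iBuOCOCl, N-methylmorpholine, THF, −15 °C; then CH2N2, Et2O, 0 °C
Reagents that add atoms: diazomethane, C=[N+]=[N-]
Why: Mixed-anhydride acylation of diazomethane (first half of an Arndt–Eistert homologation) is mild enough for the acetonide and leaves the alpha stereocentre untouched.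

Step 8
Reactants: 15 methyl (4S,5S)-5-(diazoacetyl)-2,2,4-trimethyl-1,3-dioxolane-4-carboxylate
Product: 17 methyl (4S,5R)-5-{2-[methoxy(methyl)amino]-2-oxoethyl}-2,2,4-trimethyl-1,3-dioxolane-4-carboxylate, via ketene 16 (not isolated)
Conditions: hν (365 nm LED), MeNHOMe (3 equiv), THF, 0 °C to rt
Reagents that add atoms: N,O-dimethylhydroxylamine, CNOC
Why: Photochemical Wolff rearrangement, in which the dioxolanyl carbon migrates with retention to form the C8–C8a bond and the ketene is trapped by the amine as a Weinreb amide, so C8 keeps the tartrate configuration.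

Step 9
Reactants: 17 methyl (4S,5R)-5-{2-[methoxy(methyl)amino]-2-oxoethyl}-2,2,4-trimethyl-1,3-dioxolane-4-carboxylate
Product: 18 methyl (4S,5R)-2,2,4-trimethyl-5-(2-oxopropyl)-1,3-dioxolane-4-carboxylate
Conditions: MeMgBr (1.3 equiv), THF, −78 to 0 °C; aq. NH4Cl
Reagents that add atoms: methylmagnesium bromide, C[Mg]Br
Why: Weinreb ketone synthesis, where the stable magnesium chelate prevents over-addition and the ester on the quaternary carbon is too hindered to compete at low temperature.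

Step 10
Reactants: 18 methyl (4S,5R)-2,2,4-trimethyl-5-(2-oxopropyl)-1,3-dioxolane-4-carboxylate
Product: 20 (4S,5R)-4,5-dihydroxy-4-methylcyclohexane-1,3-dione, via acetonide dione 19 (not isolated)
Conditions: LiN(iPr)2 (2.2 equiv), THF, −78 to 0 °C; then 2 M aq. HCl, THF, rt to 40 °C
Reagents that add atoms: none
Why: Intramolecular Claisen (Dieckmann-type) condensation of the kinetic methyl ketone enolate (C5) onto the C6 ester closes ring A and is driven by formation of the dione enolate, after which the strained trans-fused acetonide is hydrolysed in the acidic work-up; C7 and C8 are not enolisable and keep their configuration.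

Step 11
Reactants: 20 (4S,5R)-4,5-dihydroxy-4-methylcyclohexane-1,3-dione
Product: 21 (4S,5R)-4,5-dihydroxy-4-methyl-3-oxocyclohex-1-en-1-yl trifluoromethanesulfonate
Conditions: PhNTf2 (1.05 equiv), iPr2NEt, DMAP (cat.), CH2Cl2, 0 °C to rt
Reagents that add atoms: N-phenylbis(trifluoromethanesulfonimide), O=S(=O)(N(c1ccccc1)S(=O)(=O)C(F)(F)F)C(F)(F)F
Why: O-sulfonylation of a vinylogous acid, where the triflimide reacts only with the acidic dione enol and at the oxygen remote from the quaternary C7, leaving the ketone at C6 and the two alcohols free.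

Step 12
Reactants: 21 (4S,5R)-4,5-dihydroxy-4-methyl-3-oxocyclohex-1-en-1-yl trifluoromethanesulfonate; 13 (4R,5R)-4-ethynyl-2,2,4-trimethyl-5-[(2E,4S)-4-methylhex-2-en-2-yl]-1,3-dioxolane
Product: 22 (5R,6S)-5,6-dihydroxy-6-methyl-3-{[(4R,5R)-2,2,4-trimethyl-5-[(2E,4S)-4-methylhex-2-en-2-yl]-1,3-dioxolan-4-yl]ethynyl}cyclohex-2-en-1-one
Conditions: Pd(PPh3)2Cl2 (5 mol %), CuI (10 mol %), Et3N (3 equiv), THF, rt
Reagents that add atoms: none
Why: Sonogashira coupling of the electron-poor vinylogous triflate with the terminal alkyne forms C4–C4a at room temperature and tolerates the free hydroxyls.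

Step 13
Reactants: 22 (5R,6S)-5,6-dihydroxy-6-methyl-3-{[(4R,5R)-2,2,4-trimethyl-5-[(2E,4S)-4-methylhex-2-en-2-yl]-1,3-dioxolan-4-yl]ethynyl}cyclohex-2-en-1-one
Product: 24 (4S,5R,6S)-5,6-bis(tert-butyldimethylsilyloxy)-4-(dimethoxymethyl)-6-methyl-3-{[(4R,5R)-2,2,4-trimethyl-5-[(2E,4S)-4-methylhex-2-en-2-yl]-1,3-dioxolan-4-yl]ethynyl}cyclohex-2-en-1-one, via silyl dienol ether 23 (not isolated)
Conditions: TBSOTf (3.5 equiv), Et3N (5 equiv), CH2Cl2, −78 to 0 °C; then HC(OMe)3 (3 equiv), TMSOTf (10 mol %), −78 °C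
Reagents that add atoms: tert-butyldimethylsilyl trifluoromethanesulfonate, CC(C)(C)[Si](C)(C)OS(=O)(=O)C(F)(F)F; trimethyl orthoformate, COC(OC)OC
Why: Soft enolisation can only occur at C8a (C7 has no hydrogen), and the resulting 1-silyloxydiene attacks the dimethoxycarbenium ion at its gamma carbon (vinylogous Mukaiyama reaction) anti to the C8 silyloxy group, giving a temporary C8a centre that is lost in step 14.

Step 14
Reactants: 24 (4S,5R,6S)-5,6-bis(tert-butyldimethylsilyloxy)-4-(dimethoxymethyl)-6-methyl-3-{[(4R,5R)-2,2,4-trimethyl-5-[(2E,4S)-4-methylhex-2-en-2-yl]-1,3-dioxolan-4-yl]ethynyl}cyclohex-2-en-1-one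
Product: 26 (7S,8R)-7,8-bis(tert-butyldimethylsilyloxy)-7-methyl-3-{(4S,5R)-2,2,4-trimethyl-5-[(2E,4S)-4-methylhex-2-en-2-yl]-1,3-dioxolan-4-yl}-7,8-dihydro-6H-isochromen-6-one, via alkynyl enal 25 (not isolated)
Conditions: Ph3PAuNTf2 (5 mol %), PPTS (10 mol %), H2O (3 equiv), CH2Cl2, rt
Reagents that add atoms: water, O
Why: Proposed new method: a cationic monovalent gold catalyst converts a non-aromatic 4-oxo-2-alkynylcyclohexenecarbaldehyde (25, unmasked in situ by acetal hydrolysis and tautomerisation) directly into the 6H-isochromen-6-one by 6-endo-dig attack of the formyl oxygen on the gold-activated alkyne (O2–C3, ring B) and discharge of the pyrylium by loss of the C5 proton alpha to the C6 ketone, then protodeauration, so no oxidant is needed; the closest known reaction type is the gold-catalysed cycloisomerization of 2-alkynylbenzaldehydes to 2-benzopyrylium salts, which needs a separate oxidative dearomatization; no stereocentre is formed or touched.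

Step 15
Reactants: 26 (7S,8R)-7,8-bis(tert-butyldimethylsilyloxy)-7-methyl-3-{(4S,5R)-2,2,4-trimethyl-5-[(2E,4S)-4-methylhex-2-en-2-yl]-1,3-dioxolan-4-yl}-7,8-dihydro-6H-isochromen-6-one
Product: 27 (7S,8R)-3-[(2S,3R,4E,6S)-2,3-dihydroxy-4,6-dimethyloct-4-en-2-yl]-7,8-dihydroxy-7-methyl-7,8-dihydro-6H-isochromen-6-one
Conditions: HF (48% aq.), MeCN, 0 °C to rt
Reagents that add atoms: none
Why: Global deprotection (desilylation and acetonide hydrolysis) under weakly acidic conditions that should spare the vinylogous ester chromophore and the allylic C8 hydroxyl; no stereocentre is affected.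

## Compound list

1 | dimethyl (4S,5S)-2,2-dimethyl-1,3-dioxolane-4,5-dicarboxylate (D-tartrate acetonide) | COC(=O)[C@H]1OC(C)(C)O[C@@H]1C(=O)OC | starting material
2 | lithium ester enolate of 1 (remaining centre 5S) | COC(O[Li])=C1OC(C)(C)O[C@@H]1C(=O)OC | intermediate
3 | dimethyl (4S,5S)-2,2,4-trimethyl-1,3-dioxolane-4,5-dicarboxylate | COC(=O)[C@@]1(C)OC(C)(C)O[C@@H]1C(=O)OC | intermediate
4 | (4S,5S)-5-(methoxycarbonyl)-2,2,5-trimethyl-1,3-dioxolane-4-carboxylic acid | COC(=O)[C@@]1(C)OC(C)(C)O[C@@H]1C(=O)O | intermediate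
5 | (S)-1-bromo-2-methylbutane | BrC[C@@H](C)CC | starting material
6 | methyl (4S,5S)-5-(chlorocarbonyl)-2,2,4-trimethyl-1,3-dioxolane-4-carboxylate | COC(=O)[C@@]1(C)OC(C)(C)O[C@@H]1C(Cl)=O | intermediate
7 | (S)-2-methylbutylmagnesium bromide | Br[Mg]C[C@@H](C)CC | intermediate
8 | methyl (4S,5S)-2,2,4-trimethyl-5-[(3S)-3-methylpentanoyl]-1,3-dioxolane-4-carboxylate | COC(=O)[C@@]1(C)OC(C)(C)O[C@@H]1C(=O)C[C@@H](C)CC | intermediate
9 | lithium Z enolate of 8 (O cis to the sec-butyl group) | COC(=O)[C@@]1(C)OC(C)(C)O[C@@H]1/C(O[Li])=C/[C@@H](C)CC | intermediate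
10 | methyl (4S,5S)-2,2,4-trimethyl-5-[(1Z,3S)-3-methyl-1-(trifluoromethylsulfonyloxy)pent-1-en-1-yl]-1,3-dioxolane-4-carboxylate | COC(=O)[C@@]1(C)OC(C)(C)O[C@@H]1/C(OS(=O)(=O)C(F)(F)F)=C/[C@@H](C)CC | intermediate
11 | methyl (4S,5R)-2,2,4-trimethyl-5-[(2E,4S)-4-methylhex-2-en-2-yl]-1,3-dioxolane-4-carboxylate | COC(=O)[C@@]1(C)OC(C)(C)O[C@@H]1/C(C)=C/[C@@H](C)CC | intermediate
12 | (4S,5R)-2,2,4-trimethyl-5-[(2E,4S)-4-methylhex-2-en-2-yl]-1,3-dioxolane-4-carbaldehyde | O=C[C@@]1(C)OC(C)(C)O[C@@H]1/C(C)=C/[C@@H](C)CC | intermediate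
13 | (4R,5R)-4-ethynyl-2,2,4-trimethyl-5-[(2E,4S)-4-methylhex-2-en-2-yl]-1,3-dioxolane | C#C[C@@]1(C)OC(C)(C)O[C@@H]1/C(C)=C/[C@@H](C)CC | intermediate
14 | mixed isobutyl carbonic anhydride of 4 (4S,5S) | COC(=O)[C@@]1(C)OC(C)(C)O[C@@H]1C(=O)OC(=O)OCC(C)C | intermediate
15 | methyl (4S,5S)-5-(diazoacetyl)-2,2,4-trimethyl-1,3-dioxolane-4-carboxylate | COC(=O)[C@@]1(C)OC(C)(C)O[C@@H]1C(=O)C=[N+]=[N-] | intermediate
16 | methyl (4S,5R)-2,2,4-trimethyl-5-(2-oxoethenyl)-1,3-dioxolane-4-carboxylate (ketene) | COC(=O)[C@@]1(C)OC(C)(C)O[C@@H]1C=C=O | intermediate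
17 | methyl (4S,5R)-5-{2-[methoxy(methyl)amino]-2-oxoethyl}-2,2,4-trimethyl-1,3-dioxolane-4-carboxylate | COC(=O)[C@@]1(C)OC(C)(C)O[C@@H]1CC(=O)N(C)OC | intermediate
18 | methyl (4S,5R)-2,2,4-trimethyl-5-(2-oxopropyl)-1,3-dioxolane-4-carboxylate | COC(=O)[C@@]1(C)OC(C)(C)O[C@@H]1CC(C)=O | intermediate
19 | (3aS,7aR)-2,2,3a-trimethyltetrahydro-1,3-benzodioxole-4,6(5H,7H)-dione (trans-fused) | O=C1[C@@]2(C)OC(C)(C)O[C@@H]2CC(=O)C1 | intermediate
20 | (4S,5R)-4,5-dihydroxy-4-methylcyclohexane-1,3-dione | O=C1[C@@](C)(O)[C@H](O)CC(=O)C1 | intermediate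
21 | (4S,5R)-4,5-dihydroxy-4-methyl-3-oxocyclohex-1-en-1-yl trifluoromethanesulfonate | O=C1[C@@](C)(O)[C@H](O)CC(OS(=O)(=O)C(F)(F)F)=C1 | intermediate
22 | (5R,6S)-5,6-dihydroxy-6-methyl-3-{[(4R,5R)-2,2,4-trimethyl-5-[(2E,4S)-4-methylhex-2-en-2-yl]-1,3-dioxolan-4-yl]ethynyl}cyclohex-2-en-1-one | O=C1[C@@](C)(O)[C@H](O)CC(C#C[C@@]2(C)OC(C)(C)O[C@@H]2/C(C)=C/[C@@H](C)CC)=C1 | intermediate
23 | tris(tert-butyldimethylsilyl) derivative of 22: 1,5,6-tris(silyloxy)-6-methyl-3-alkynylcyclohexa-1,3-diene, centres as in 22 | CC(C)(C)[Si](C)(C)OC1=CC(C#C[C@@]2(C)OC(C)(C)O[C@@H]2/C(C)=C/[C@@H](C)CC)=C[C@@H](O[Si](C)(C)C(C)(C)C)[C@]1(C)O[Si](C)(C)C(C)(C)C | intermediate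
24 | (4S,5R,6S)-5,6-bis(tert-butyldimethylsilyloxy)-4-(dimethoxymethyl)-6-methyl-3-{[(4R,5R)-2,2,4-trimethyl-5-[(2E,4S)-4-methylhex-2-en-2-yl]-1,3-dioxolan-4-yl]ethynyl}cyclohex-2-en-1-one | O=C1C=C(C#C[C@@]2(C)OC(C)(C)O[C@@H]2/C(C)=C/[C@@H](C)CC)[C@H](C(OC)OC)[C@@H](O[Si](C)(C)C(C)(C)C)[C@]1(C)O[Si](C)(C)C(C)(C)C | intermediate
25 | (5S,6R)-5,6-bis(tert-butyldimethylsilyloxy)-5-methyl-4-oxo-2-{[(4R,5R)-2,2,4-trimethyl-5-[(2E,4S)-4-methylhex-2-en-2-yl]-1,3-dioxolan-4-yl]ethynyl}cyclohex-1-ene-1-carbaldehyde | O=CC1=C(C#C[C@@]2(C)OC(C)(C)O[C@@H]2/C(C)=C/[C@@H](C)CC)CC(=O)[C@@](C)(O[Si](C)(C)C(C)(C)C)[C@@H]1O[Si](C)(C)C(C)(C)C | intermediate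
26 | (7S,8R)-7,8-bis(tert-butyldimethylsilyloxy)-7-methyl-3-{(4S,5R)-2,2,4-trimethyl-5-[(2E,4S)-4-methylhex-2-en-2-yl]-1,3-dioxolan-4-yl}-7,8-dihydro-6H-isochromen-6-one | CC[C@H](C)/C=C(\C)[C@H]3OC(C)(C)O[C@]3(C)C1=CC2=CC(=O)[C@@](C)(O[Si](C)(C)C(C)(C)C)[C@H](O[Si](C)(C)C(C)(C)C)C2=CO1 | intermediate
27 | (7S,8R)-3-[(2S,3R,4E,6S)-2,3-dihydroxy-4,6-dimethyloct-4-en-2-yl]-7,8-dihydroxy-7-methyl-7,8-dihydro-6H-isochromen-6-one | CC[C@H](C)/C=C(\C)[C@@H](O)[C@](C)(O)C1=CC2=CC(=O)[C@@](C)(O)[C@H](O)C2=CO1 | target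

## Step count and risks

Total steps: 15. Longest linear sequence: 11 (steps 1, 2, 7, 8, 9, 10, 11, 12, 13, 14, 15). The side-chain branch is steps 1–6, joining at step 12.

Steps most likely to fail:

Step 14 (the proposed new method). The gold step could give 5-exo closure, attack by other oxygens, or simply stall on the hindered acetal. The fallback uses known chemistry and sets out from 24. Pyrrolidine adds in conjugate (1,6) fashion to the enynone to give the dienaminone F1 (pyrrolidine, MeCN, rt). Aqueous acetic acid in THF then hydrolyses the enamine to the C3 ketone and the acetal to the C1 aldehyde, and the resulting 1,5-dicarbonyl compound closes by the classical acid-mediated cyclodehydration to the pyran. The sequence comes back to the route at 26.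

Step 10. Ring closure onto the trans-disposed dioxolane may be slowed by strain, and the small, polar diol 20 is awkward to isolate. The fallback sets out from 18 and replaces the cyclic protecting group before cyclisation. Aqueous acetic acid removes the acetonide to give the diol F2. TESOTf and 2,6-lutidine give the bis(triethylsilyl) ether F3. Claisen condensation with LiN(iPr)2 then proceeds on an unstrained, acyclic-protected substrate to give the dione F4, and HF·pyridine removes the silyl groups. The sequence comes back to the route at 20.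

Step 13. Attack at the crowded gamma carbon C8a may lose out to attack at C5, or silylation of the tertiary alcohol may be incomplete. The fallback sets out from 22 and introduces C1 by condensation instead of by a silyl dienol ether. TBSOTf and 2,6-lutidine give the bis(silyl) ether F5. Heating with tert-butoxybis(dimethylamino)methane condenses the only enolisable position, C8a, to the enaminone F6. Mild aqueous acid (PPTS, wet acetone) hydrolyses the enamine, and the sequence comes back to the route at 25, the intermediate of step 14.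

Further compounds

F1 | step 14 | pyrrolidine 1,6-adduct of 24 (pyrrolidin-1-yl on C3, drawn cis to C4a, geometry inconsequential; other centres as in 24) | O=C1C=C(/C=C(\N2CCCC2)[C@@]3(C)OC(C)(C)O[C@@H]3/C(C)=C/[C@@H](C)CC)[C@H](C(OC)OC)[C@@H](O[Si](C)(C)C(C)(C)C)[C@]1(C)O[Si](C)(C)C(C)(C)C
F2 | step 10 | methyl (2S,3R)-2,3-dihydroxy-2-methyl-5-oxohexanoate | COC(=O)[C@@](C)(O)[C@H](O)CC(C)=O
F3 | step 10 | methyl (2S,3R)-2-methyl-5-oxo-2,3-bis(triethylsilyloxy)hexanoate | COC(=O)[C@@](C)(O[Si](CC)(CC)CC)[C@H](O[Si](CC)(CC)CC)CC(C)=O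
F4 | step 10 | (4S,5R)-4-methyl-4,5-bis(triethylsilyloxy)cyclohexane-1,3-dione | O=C1[C@@](C)(O[Si](CC)(CC)CC)[C@H](O[Si](CC)(CC)CC)CC(=O)C1
F5 | step 13 | (5R,6S)-5,6-bis(tert-butyldimethylsilyloxy)-6-methyl-3-{[(4R,5R)-2,2,4-trimethyl-5-[(2E,4S)-4-methylhex-2-en-2-yl]-1,3-dioxolan-4-yl]ethynyl}cyclohex-2-en-1-one | O=C1C=C(C#C[C@@]2(C)OC(C)(C)O[C@@H]2/C(C)=C/[C@@H](C)CC)C[C@@H](O[Si](C)(C)C(C)(C)C)[C@]1(C)O[Si](C)(C)C(C)(C)C
F6 | step 13 | C8a-(dimethylaminomethylidene) derivative of F5 (amino group on the C4a side; ring centres as in 25) | CN(C)/C=C1\C(C#C[C@@]2(C)OC(C)(C)O[C@@H]2/C(C)=C/[C@@H](C)CC)=CC(=O)[C@@](C)(O[Si](C)(C)C(C)(C)C)[C@@H]1O[Si](C)(C)C(C)(C)C
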